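Ar = 3,4-bis(tert-butyldimethylsilyloxy)-5-methoxyphenyl; geranyl = (2E)-3,7-dimethylocta-2,6-dien-1-yl; flavanone numbering (O1, C2–C4, C4a, C5–C8, C8a) is used for the target.

**Retrosynthetic overview**
- The strategy rests on ring A (C4a, C5, C6, C7, C8, C8a): the geranyl-bearing C6 lies between the oxygenated C5 and C7, and C8 is the only C–H.
- Target 22 comes from tris-silyl flavanone 21 by buffered fluoride; ring A of 21 is cut into diazoketone 11 (ring C, O1 and (S)-C2 already present) and geranyl siloxyalkyne 16.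
- 11 comes from pyranone ester 7, made by an asymmetric aldol/cyclodehydration (stepwise hetero-Diels–Alder) of aldehyde 2 with bis-silyloxy diene 4; C2 is set here.
- 16 comes from geranyl bromide by copper-catalysed ethynylation, then oxidation of the acetylide to the ynolate and O-silylation.
- Ring order: B (bought) → C (step 3) → A (step 8).

Key step: step 8

Remark (assumption): diene 4 is drawn as the 2Z isomer; either geometry leads to the same hydroxy diketo ester 6.
Remark (design): the ketene is generated with light, not a metal. Rh2(OAc)4 (divalent rhodium) would give a carbenoid that adds to the electron-rich alkyne instead of rearranging, and silver salts activate siloxyalkynes.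

**Route**

Step 1
Reactants: 1 3,4-dihydroxy-5-methoxybenzaldehyde
Product: 2 3,4-bis(tert-butyldimethylsilyloxy)-5-methoxybenzaldehyde
Conditions: TBSCl (2.5 equiv), imidazole, DMF, rt
Reagents that add atoms: tert-butyldimethylsilyl chloride, CC(C)(C)[Si](C)(C)Cl
Why: Standard silylation of both phenols, which masks the catechol as fluoride-labile ethers that tolerate Lewis acid, TFA and heat.

Step 2
Reactants: 3 methyl 2,4-dioxopentanoate
Product: 4 methyl (2Z)-2,4-bis(trimethylsilyloxy)penta-2,4-dienoate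
Conditions: TMSOTf (2.2 equiv), Et3N (2.5 equiv), Et2O, 0 °C to rt; filtered, concentrated and used directly
Reagents that add atoms: trimethylsilyl trifluoromethanesulfonate, C[Si](C)(C)OS(=O)(=O)C(F)(F)F
Why: Soft enolisation of the 1,3-dicarbonyl unit and then of the remaining methyl ketone gives the bis(silyl enol ether), as in the preparation of 1,3-bis(silyloxy)dienes from 1,3-diketones.

Step 3
Reactants: 2 3,4-bis(tert-butyldimethylsilyloxy)-5-methoxybenzaldehyde; 4 methyl (2Z)-2,4-bis(trimethylsilyloxy)penta-2,4-dienoate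
Product: 7 methyl (2S)-2-Ar-4-oxo-3,4-dihydro-2H-pyran-6-carboxylate, via aldol adduct 5 (not isolated), via hydroxy diketo ester 6 (not isolated)
Conditions: Ti(OiPr)4 (20 mol%), (S)-BINOL (22 mol%), 4 Å MS, THF, −78 to 0 °C; then TFA, CH2Cl2, 0 °C to rt
Reagents that add atoms: none
Why: Titanium–BINOL-catalysed Mukaiyama aldol of the terminal CH2 of 4 (the stepwise form of a Danishefsky-type hetero-Diels–Alder) should add to the Si face of the aldehyde with the (S)-ligand, by analogy with related additions to aryl aldehydes, setting (S) at the future C2; TFA then removes the TMS groups and cyclodehydrates 6 to the dihydropyranone.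

Step 4
Reactants: 7 methyl (2S)-2-Ar-4-oxo-3,4-dihydro-2H-pyran-6-carboxylate
Product: 9 (2S)-2-Ar-4-oxo-3,4-dihydro-2H-pyran-6-carboxylic acid, via stannyl ester 8 (not isolated)
Conditions: Me3SnOH (4 equiv), ClCH2CH2Cl, 70 °C; then cold 5% aq. HCl wash
Reagents that add atoms: trimethyltin hydroxide, C[Sn](C)(C)O
Why: Trimethyltin hydroxide cleaves methyl esters under nearly neutral conditions, avoiding the hydroxide-induced ring opening at C2–O1 (which would racemise C2) and the loss of aryl silyl ethers expected with alkali hydroxide.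

Step 5
Reactants: 9 (2S)-2-Ar-4-oxo-3,4-dihydro-2H-pyran-6-carboxylic acid
Product: 11 (2S)-6-(diazoacetyl)-2-Ar-2,3-dihydro-4H-pyran-4-one, via acid chloride 10 (not isolated)
Conditions: 1-chloro-N,N,2-trimethylprop-1-en-1-amine, CH2Cl2, 0 °C to rt; then CH2N2 (4 equiv), Et2O, −20 to 0 °C, dark
Reagents that add atoms: diazomethane, C=[N+]=[N-]
Why: Neutral acid chloride formation followed by acylation of diazomethane (first stage of the Arndt–Eistert sequence) works here because 10 has no alpha hydrogen and so cannot form a ketene, and excess diazomethane consumes the HCl.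

Step 6
Reactants: 12 geranyl bromide
Product: 13 (4E)-5,9-dimethyldeca-4,8-dien-1-yne
Conditions: HC≡CMgBr (3 equiv), CuCl (10 mol%), THF, 0 °C to rt
Reagents that add atoms: ethynylmagnesium bromide, C#C[Mg]Br
Why: Copper-catalysed coupling of an alkynyl Grignard reagent with a primary allylic bromide gives the skipped enyne by direct substitution with the E alkene retained; excess Grignard suppresses double alkylation.

Step 7
Reactants: 13 (4E)-5,9-dimethyldeca-4,8-dien-1-yne
Product: 16 (4E)-5,9-dimethyl-1-(triisopropylsilyloxy)deca-4,8-dien-1-yne, via lithium acetylide 14 (not isolated), via lithium ynolate 15 (not isolated)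
Conditions: n-BuLi, THF, −78 °C; t-BuOOLi (from t-BuOOH and LiHMDS), −78 to 0 °C; TIPSOTf, −78 °C to rt
Reagents that add atoms: tert-butyl hydroperoxide (as its lithium salt), CC(C)(C)OO; triisopropylsilyl trifluoromethanesulfonate, CC(C)[Si](OS(=O)(=O)C(F)(F)F)(C(C)C)C(C)C
Why: Electrophilic oxygen transfer from lithium tert-butyl peroxide to the acetylide carbon gives the ynolate, and the bulky silyl triflate traps it on oxygen to give the siloxyalkyne, a known acetylide-oxidation route to these compounds.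

Step 8
Reactants: 11 (2S)-6-(diazoacetyl)-2-Ar-2,3-dihydro-4H-pyran-4-one; 16 (4E)-5,9-dimethyl-1-(triisopropylsilyloxy)deca-4,8-dien-1-yne
Product: 21 (2S)-2-Ar-6-geranyl-5-hydroxy-7-(triisopropylsilyloxy)chroman-4-one, via vinylketene 17 (not isolated), via cyclobutenone 18 (not isolated), via dienylketene 19 (not isolated), via cyclohexadienone 20 (not isolated)
Conditions: 16 (1.5 equiv), hν (LED, 405–450 nm), degassed ClCH2CH2Cl, 0.03 M, rt; then 80 °C, dark
Reagents that add atoms: none
Why: Light expels N2 from 11 and the pyranone C6 (future C8a) shifts to the diazo carbon (Wolff rearrangement), giving vinylketene 17 whose alkene is the pyranone C5=C6 bond. The electron-rich alkyne 16 adds to the ketene C=C by [2+2] cycloaddition to give 18, which opens thermally (4π electrocyclic) to dienylketene 19; 6π electrocyclisation onto the pyranone C5 (future C4a) gives 20, and enolisation aromatises it to 21. The closest known reaction type is the Danheiser benzannulation of alpha,beta-unsaturated alpha'-diazo ketones with siloxyalkynes, which gives resorcinol monosilyl ethers. The transient four-membered ring closes by [2+2] cycloaddition (C5–C6 and C7–C8), and ring A closes by thermal disrotatory 6π electrocyclisation forming C4a–C5, after C8–C8a was made in the Wolff shift. No stereocentre is created in the product: the sp3 carbons of 18 and 20 are erased on aromatisation, and C2 is a bystander under neutral, base-free conditions, so the (S) configuration from step 3 should persist. The step needs a regioselective ketene–alkyne union, secured by the polarisation of 16: its nucleophilic geranyl-bearing carbon bonds to the ketene carbonyl carbon, so geranyl lands on C6 between the C5 hydroxyl and the C7 silyl ether and C8 is left as the only C–H.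

Step 9
Reactants: 21 (2S)-2-Ar-6-geranyl-5-hydroxy-7-(triisopropylsilyloxy)chroman-4-one
Product: 22 (2S)-2-(3,4-dihydroxy-5-methoxyphenyl)-6-geranyl-5,7-dihydroxychroman-4-one (target)
Conditions: TBAF, AcOH (1:1, 4 equiv), THF, 0 °C to rt, argon
Reagents that add atoms: none
Why: Acetic acid-buffered fluoride cleaves the three aryl silyl ethers without generating free phenoxide, so the retro-oxa-Michael opening of ring C (racemisation through the chalcone) and catechol oxidation should be suppressed, and the geranyl alkenes are untouched.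

**Compound list**
1 | 3,4-dihydroxy-5-methoxybenzaldehyde | COc1cc(C=O)cc(O)c1O | starting material
2 | 3,4-bis(tert-butyldimethylsilyloxy)-5-methoxybenzaldehyde | COc1cc(C=O)cc(O[Si](C)(C)C(C)(C)C)c1O[Si](C)(C)C(C)(C)C | intermediate
3 | methyl 2,4-dioxopentanoate | COC(=O)C(=O)CC(C)=O | starting material
4 | methyl (2Z)-2,4-bis(trimethylsilyloxy)penta-2,4-dienoate | C=C(O[Si](C)(C)C)/C=C(\O[Si](C)(C)C)C(=O)OC | intermediate
5 | methyl (2Z,6S)-6-Ar-4-oxo-2,6-bis(trimethylsilyloxy)hex-2-enoate | COC(=O)/C(O[Si](C)(C)C)=C/C(=O)C[C@H](O[Si](C)(C)C)c1cc(OC)c(O[Si](C)(C)C(C)(C)C)c(O[Si](C)(C)C(C)(C)C)c1 | intermediate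
6 | methyl (6S)-6-Ar-6-hydroxy-2,4-dioxohexanoate | COC(=O)C(=O)CC(=O)C[C@H](O)c1cc(OC)c(O[Si](C)(C)C(C)(C)C)c(O[Si](C)(C)C(C)(C)C)c1 | intermediate
7 | methyl (2S)-2-Ar-4-oxo-3,4-dihydro-2H-pyran-6-carboxylate | COc1cc([C@@H]2CC(=O)C=C(C(=O)OC)O2)cc(O[Si](C)(C)C(C)(C)C)c1O[Si](C)(C)C(C)(C)C | intermediate
8 | trimethylstannyl (2S)-2-Ar-4-oxo-3,4-dihydro-2H-pyran-6-carboxylate | COc1cc([C@@H]2CC(=O)C=C(C(=O)O[Sn](C)(C)C)O2)cc(O[Si](C)(C)C(C)(C)C)c1O[Si](C)(C)C(C)(C)C | intermediate
9 | (2S)-2-Ar-4-oxo-3,4-dihydro-2H-pyran-6-carboxylic acid | COc1cc([C@@H]2CC(=O)C=C(C(=O)O)O2)cc(O[Si](C)(C)C(C)(C)C)c1O[Si](C)(C)C(C)(C)C | intermediate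
10 | (2S)-2-Ar-4-oxo-3,4-dihydro-2H-pyran-6-carbonyl chloride | COc1cc([C@@H]2CC(=O)C=C(C(=O)Cl)O2)cc(O[Si](C)(C)C(C)(C)C)c1O[Si](C)(C)C(C)(C)C | intermediate
11 | (2S)-6-(diazoacetyl)-2-Ar-2,3-dihydro-4H-pyran-4-one | COc1cc([C@@H]2CC(=O)C=C(C(=O)C=[N+]=[N-])O2)cc(O[Si](C)(C)C(C)(C)C)c1O[Si](C)(C)C(C)(C)C | intermediate
12 | geranyl bromide, (2E)-1-bromo-3,7-dimethylocta-2,6-diene | CC(C)=CCC/C(C)=C/CBr | starting material
13 | (4E)-5,9-dimethyldeca-4,8-dien-1-yne | CC(C)=CCC/C(C)=C/CC#C | intermediate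
14 | lithium (4E)-5,9-dimethyldeca-4,8-dien-1-yn-1-ide | CC(C)=CCC/C(C)=C/CC#C[Li] | intermediate
15 | lithium (4E)-5,9-dimethyldeca-4,8-dien-1-yn-1-olate | CC(C)=CCC/C(C)=C/CC#C[O-].[Li+] | intermediate
16 | (4E)-5,9-dimethyl-1-(triisopropylsilyloxy)deca-4,8-dien-1-yne | CC(C)=CCC/C(C)=C/CC#CO[Si](C(C)C)(C(C)C)C(C)C | intermediate
17 | (2S)-2-Ar-6-(2-oxoethenyl)-2,3-dihydro-4H-pyran-4-one (vinylketene) | COc1cc([C@@H]2CC(=O)C=C(C=C=O)O2)cc(O[Si](C)(C)C(C)(C)C)c1O[Si](C)(C)C(C)(C)C | intermediate
18 | 4-[(2S)-2-Ar-4-oxo-3,4-dihydro-2H-pyran-6-yl]-2-geranyl-3-(triisopropylsilyloxy)cyclobut-2-en-1-one (epimers at the ring sp3 carbon) | COc1cc([C@@H]2CC(=O)C=C(C3C(=O)C(C/C=C(\C)CCC=C(C)C)=C3O[Si](C(C)C)(C(C)C)C(C)C)O2)cc(O[Si](C)(C)C(C)(C)C)c1O[Si](C)(C)C(C)(C)C | intermediate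
19 | dienylketene, 4-[(2S)-2-Ar-4-oxo-3,4-dihydro-2H-pyran-6-yl]-2-geranyl-3-(triisopropylsilyloxy)buta-1,3-dien-1-one, drawn with the pyranonyl group cis to the ketene-bearing carbon | O=C=C(C/C=C(\C)CCC=C(C)C)/C(O[Si](C(C)C)(C(C)C)C(C)C)=C\C1=CC(=O)C[C@@H](c2cc(OC)c(O[Si](C)(C)C(C)(C)C)c(O[Si](C)(C)C(C)(C)C)c2)O1 | intermediate
20 | (2S)-2-Ar-6-geranyl-7-(triisopropylsilyloxy)-2,3-dihydro-4H-chromene-4,5(4aH)-dione (4a-H keto tautomer) | O=C1C(C/C=C(\C)CCC=C(C)C)=C(O[Si](C(C)C)(C(C)C)C(C)C)C=C2O[C@H](c3cc(OC)c(O[Si](C)(C)C(C)(C)C)c(O[Si](C)(C)C(C)(C)C)c3)CC(=O)C12 | intermediate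
21 | (2S)-2-Ar-6-geranyl-5-hydroxy-7-(triisopropylsilyloxy)chroman-4-one | COc1cc([C@@H]2CC(=O)c3c(cc(O[Si](C(C)C)(C(C)C)C(C)C)c(C/C=C(\C)CCC=C(C)C)c3O)O2)cc(O[Si](C)(C)C(C)(C)C)c1O[Si](C)(C)C(C)(C)C | intermediate
22 | (2S)-2-(3,4-dihydroxy-5-methoxyphenyl)-6-geranyl-5,7-dihydroxychroman-4-one | COc1cc([C@@H]2CC(=O)c3c(cc(O)c(C/C=C(\C)CCC=C(C)C)c3O)O2)cc(O)c1O | target

**Step count**
Total steps: 9. Longest linear sequence: 6 steps (1, 3, 4, 5, 8, 9).

**Steps most likely to fail**

Step 8. Excitation of the enone or of the chelated flavanone product may compete with diazo photolysis. The acyl-substituted vinylketene may also dimerise before it meets the alkyne, or the cascade may stall at the cyclobutenone. The fallback generates the same ketene thermally, without light, and sets out from 11. Silver-promoted Wolff rearrangement in water (PhCO2Ag, Et3N, THF/H2O, dark; the Arndt–Eistert homologation) should give [(2S)-2-Ar-4-oxo-3,4-dihydro-2H-pyran-6-yl]acetic acid F1. 1-Chloro-N,N,2-trimethylprop-1-en-1-amine in CH2Cl2 should convert it into [(2S)-2-Ar-4-oxo-3,4-dihydro-2H-pyran-6-yl]acetyl chloride F2. Slow addition of Et3N to F2 and 16 in toluene (rt, then 80 °C) dehydrochlorinates F2. The fallback comes back to the route at vinylketene 17, which is carried through 18–20 to 21 in the same flask.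

Step 3. The ester group lowers the nucleophilicity of diene 4, so the catalysed aldol may be slow and poorly face-selective. Acid-promoted ionisation at the electron-rich benzylic carbon during the TFA cyclisation may also erode the enantiomeric purity. The fallback separates stereocontrol from C–C bond formation to the diketo ester and sets out from 2.
- Brown allylation with (−)-B-allyldiisopinocampheylborane (Et2O, −78 °C; NaOH, H2O2) should add to the Si face and give (1S)-1-Ar-but-3-en-1-ol F3.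
- TESCl and imidazole give its triethylsilyl ether, (1S)-1-Ar-1-(triethylsilyloxy)but-3-ene F4.
- Wacker oxidation (PdCl2 cat., CuCl, O2, DMF/H2O) gives (4S)-4-Ar-4-(triethylsilyloxy)butan-2-one F5.
- Claisen condensation of the kinetic methyl enolate (LiHMDS, THF, −78 °C) with dimethyl oxalate gives methyl (6S)-6-Ar-2,4-dioxo-6-(triethylsilyloxy)hexanoate F6.
- TFA in wet CH2Cl2 removes the triethylsilyl group. The fallback comes back to the route at 6, which cyclodehydrates to 7 as in step 3.

Step 5. Diazomethane may add as a 1,3-dipole across the doubly activated C5=C6 bond of the pyranone faster than it is acylated, giving pyrazolines. The fallback installs the diazo group by diazo transfer and sets out from acid chloride 10, made from 9 as in step 5. Negishi acylation (MeZnCl, Pd(PPh3)4, THF, 0 °C) should give (2S)-6-acetyl-2-Ar-2,3-dihydro-4H-pyran-4-one F7. Kinetic enolisation of the acetyl group (LiHMDS, THF, −78 °C) and trapping with CF3CO2CH2CF3 gives (2S)-2-Ar-6-(4,4,4-trifluoro-3-oxobutanoyl)-2,3-dihydro-4H-pyran-4-one F8, not isolated. Detrifluoroacetylative diazo transfer (MsN3, Et3N, H2O, MeCN, rt) should then give the diazoketone, and the fallback comes back to the route at 11. Competing deprotonation at C3 would have to be held back by low temperature and exactly one equivalent of base.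

Further compounds
F1 | step 8 | [(2S)-2-Ar-4-oxo-3,4-dihydro-2H-pyran-6-yl]acetic acid | COc1cc([C@@H]2CC(=O)C=C(CC(=O)O)O2)cc(O[Si](C)(C)C(C)(C)C)c1O[Si](C)(C)C(C)(C)C
F2 | step 8 | [(2S)-2-Ar-4-oxo-3,4-dihydro-2H-pyran-6-yl]acetyl chloride | COc1cc([C@@H]2CC(=O)C=C(CC(=O)Cl)O2)cc(O[Si](C)(C)C(C)(C)C)c1O[Si](C)(C)C(C)(C)C
F3 | step 3 | (1S)-1-Ar-but-3-en-1-ol | C=CC[C@H](O)c1cc(OC)c(O[Si](C)(C)C(C)(C)C)c(O[Si](C)(C)C(C)(C)C)c1
F4 | step 3 | (1S)-1-Ar-1-(triethylsilyloxy)but-3-ene | C=CC[C@H](O[Si](CC)(CC)CC)c1cc(OC)c(O[Si](C)(C)C(C)(C)C)c(O[Si](C)(C)C(C)(C)C)c1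
F5 | step 3 | (4S)-4-Ar-4-(triethylsilyloxy)butan-2-one | CC(=O)C[C@H](O[Si](CC)(CC)CC)c1cc(OC)c(O[Si](C)(C)C(C)(C)C)c(O[Si](C)(C)C(C)(C)C)c1
F6 | step 3 | methyl (6S)-6-Ar-2,4-dioxo-6-(triethylsilyloxy)hexanoate | COC(=O)C(=O)CC(=O)C[C@H](O[Si](CC)(CC)CC)c1cc(OC)c(O[Si](C)(C)C(C)(C)C)c(O[Si](C)(C)C(C)(C)C)c1
F7 | step 5 | (2S)-6-acetyl-2-Ar-2,3-dihydro-4H-pyran-4-one | COc1cc([C@@H]2CC(=O)C=C(C(C)=O)O2)cc(O[Si](C)(C)C(C)(C)C)c1O[Si](C)(C)C(C)(C)C
F8 | step 5 | (2S)-2-Ar-6-(4,4,4-trifluoro-3-oxobutanoyl)-2,3-dihydro-4H-pyran-4-one | COc1cc([C@@H]2CC(=O)C=C(C(=O)CC(=O)C(F)(F)F)O2)cc(O[Si](C)(C)C(C)(C)C)c1O[Si](C)(C)C(C)(C)C
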